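**Plan**

- Numbering used throughout: ring carbons C1–C10; C6 carries the lactone oxygen, C7 carries C11 (C11=C13 methylene, C12 carbonyl), C8 the ester oxygen, C10 the formyl carbon C14, C4 the hydroxymethyl carbon C15. PMB = 4-methoxybenzyl, TES = triethylsilyl, TBS = tert-butyldimethylsilyl.
- Retrosynthesis: the C15 silyl group, the C14 oxidation level and the C8 acyl group are adjusted last. The ten-membered ring is opened at C1=C10 (ring-closing metathesis). The lactone is then removed by cutting O–C6 and C11–C7 together, which leaves an acyclic (4E,6E)-diene C4=C5–C6=C7 and 2-bromoacrylic acid. The diene is cut at C4=C5 (Horner–Wadsworth–Emmons) and C6=C7 (Wittig), and the C8–C10/C14 arm at C9–C10 (epoxide opening).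
- Forward order: chain assembly from methyl (R)-glycidate, then the five-membered lactone ring (step 10), then the ten-membered carbocycle (step 13), then adjustment at C8, C14 and C15.
- Enabling feature: C6 is both the lactone carbinol carbon and allylic to C4=C5. A C6=C7 double bond conjugated with C4=C5 therefore makes C7 the diene terminus that takes carbon and C6 the end of an η3-allyl (C6–C5–C4) that takes the carboxylate oxygen. The five-membered lactone ring closes and C4=C5 stays exactly where the target has it.
- Stereochemistry: C8 from methyl (R)-glycidate; C7 from C8 by 1,2-induction in step 10; C6 from the E geometry of C6=C7 and syn addition of carbon and oxygen; the acyl stereocentre from (R)-2-methylbutanoic acid; C4=C5 geometry from the Horner–Wadsworth–Emmons step; C1=C10 geometry from ring strain in the metathesis.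

Key step: step 10

Remark: (2E)-5-bromopent-2-ene and (2R)-2-methylbutanoic acid are taken as purchasable; the geometry of the propenyl end group is immaterial because this unit leaves as propene in step 13.

**Route**

Step 1
Reactants: 1 2-bromoprop-2-en-1-ol
Product: 2 2-bromoallyl 4-methoxybenzyl ether
Conditions: NaH, 4-MeOC6H4CH2Cl, n-Bu4NI (cat.), THF, 0 °C to rt
Reagents that add atoms: 4-methoxybenzyl chloride, COc1ccc(CCl)cc1
Why: Williamson ether synthesis on the alkoxide of 1; a benzyl-type ether is chosen over a silyl ether because it cannot migrate from oxygen to carbon when the vinyl bromide is metalated in step 2.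

Step 2
Reactants: 2 2-bromoallyl 4-methoxybenzyl ether; 3 methyl (R)-glycidate
Product: 6 methyl (2R)-2-hydroxy-4-(PMB-oxymethyl)pent-4-enoate, via vinyllithium 4 (not isolated), via vinylmagnesium bromide 5 (not isolated)
Conditions: t-BuLi (2.0 equiv), Et2O, −78 °C; MgBr2·OEt2, −78 °C; CuI (15 mol %), then 3, THF, −78 to −40 °C; aq. NH4Cl
Reagents that add atoms: none
Why: Bromine–lithium exchange at −78 °C, transmetalation to the Grignard reagent and copper-catalysed SN2 opening of the glycidate at its unsubstituted carbon form C9–C10; the epoxide stereocentre becomes C8 and is not touched.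

Step 3
Reactants: 6 methyl (2R)-2-hydroxy-4-(PMB-oxymethyl)pent-4-enoate
Product: 7 methyl (2R)-4-(PMB-oxymethyl)-2-(triethylsilyloxy)pent-4-enoate
Conditions: Et3SiCl, imidazole, DMF, 0 °C
Reagents that add atoms: chlorotriethylsilane, CC[Si](Cl)(CC)CC
Why: Standard silylation of a secondary alcohol; the TES ether is the bulky, non-coordinating group that directs step 10 and can later be removed beside TBS and PMB.

Step 4
Reactants: 7 methyl (2R)-4-(PMB-oxymethyl)-2-(triethylsilyloxy)pent-4-enoate
Product: 8 (2R)-4-(PMB-oxymethyl)-2-(triethylsilyloxy)pent-4-enal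
Conditions: i-Bu2AlH (1.1 equiv), CH2Cl2, −78 °C; MeOH, aq. Rochelle salt
Reagents that add atoms: none
Why: Partial reduction of an α-silyloxy ester by i-Bu2AlH stops at the aldehyde because the aluminium hemiacetal survives at −78 °C; C8 is not epimerised under these non-basic conditions.

Step 5
Reactants: 8 (2R)-4-(PMB-oxymethyl)-2-(triethylsilyloxy)pent-4-enal; 9 (triphenylphosphoranylidene)acetaldehyde
Product: 10 (2E,4R)-6-(PMB-oxymethyl)-4-(triethylsilyloxy)hepta-2,6-dienal
Conditions: toluene, 80 °C
Reagents that add atoms: none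
Why: Wittig reaction of the stabilised formyl ylide should give the (E)-enal, forming C6=C7 and bringing in C5 and C6.

Step 6
Reactants: 11 triethyl phosphonoacetate; 12 (2E)-5-bromopent-2-ene
Product: 13 ethyl (5E)-2-(diethoxyphosphoryl)hept-5-enoate (racemic)
Conditions: NaH, 11 in excess, THF/DMF, 0 to 50 °C
Reagents that add atoms: none
Why: C-alkylation of the sodium salt of the phosphonoacetate with a primary bromide; excess 11 suppresses dialkylation.

Step 7
Reactants: 10 (2E,4R)-6-(PMB-oxymethyl)-4-(triethylsilyloxy)hepta-2,6-dienal; 13 ethyl (5E)-2-(diethoxyphosphoryl)hept-5-enoate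
Product: 14 ethyl (2E,4E,6R)-8-(PMB-oxymethyl)-2-[(3E)-pent-3-enyl]-6-(triethylsilyloxy)nona-2,4,8-trienoate
Conditions: NaH, THF, 0 °C; then 10, 0 °C to rt
Reagents that add atoms: none
Why: Horner–Wadsworth–Emmons olefination with an α-alkyl phosphonoacetate forms C4=C5 with the ester carbon (C15) trans to C6, the usual E outcome for this reagent class; any Z isomer is removed by chromatography.

Step 8
Reactants: 14 ethyl (2E,4E,6R)-8-(PMB-oxymethyl)-2-[(3E)-pent-3-enyl]-6-(triethylsilyloxy)nona-2,4,8-trienoate
Product: 15 (2E,4E,6R)-8-(PMB-oxymethyl)-2-[(3E)-pent-3-enyl]-6-(triethylsilyloxy)nona-2,4,8-trien-1-ol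
Conditions: i-Bu2AlH (2.5 equiv), CH2Cl2, −78 °C
Reagents that add atoms: none
Why: 1,2-Reduction of the conjugated ester by i-Bu2AlH gives the allylic alcohol (C15–OH) and leaves the diene, silyl ether and PMB ether alone.

Step 9
Reactants: 15 (2E,4E,6R)-8-(PMB-oxymethyl)-2-[(3E)-pent-3-enyl]-6-(triethylsilyloxy)nona-2,4,8-trien-1-ol
Product: 16 TBS ether of 15 (acyclic diene C4=C5–C6=C7 with C15–OTBS, C8–OTES, C14–OPMB)
Conditions: t-BuMe2SiCl, imidazole, CH2Cl2, 0 °C to rt
Reagents that add atoms: tert-butylchlorodimethylsilane, CC(C)(C)[Si](C)(C)Cl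
Why: Silylation of the primary allylic alcohol; C15–OH must stay masked until C14 has been oxidised.

Step 10
Reactants: 16 TBS ether of 15; 17 2-bromoprop-2-enoic acid
Product: 18 trans-α-methylene-γ-butyrolactone (O on C6, C11 on C7) with the (E)-2-(TBS-oxymethyl)hepta-1,5-dienyl chain on C6 and the (R)-CH(OTES)CH2C(=CH2)CH2OPMB chain on C7
Conditions: Pd(OAc)2 (10 mol %), P(2-furyl)3 (20 mol %), Ag2CO3 (1.0 equiv), 17 (1.5 equiv), DMF, 60 °C
Reagents that add atoms: none
Why: Zerovalent palladium (from Pd(OAc)2 and the phosphine) inserts into the C–Br bond of 17; after silver has removed bromide the α-carboxyvinylpalladium adds syn across C6=C7, carbon going to the diene terminus C7 (bond C11–C7) and palladium to C6, where it is held as an η3-allyl over C6–C5–C4, and the carboxylate already bound to palladium is then transferred to C6 on the same face (C–O reductive elimination, bond O–C6), which regenerates zerovalent palladium. The closest known reaction type is the Larock heteroannulation of 1,3-dienes by vinylic or aryl halides that carry a carboxylic acid, alcohol or amine. The one ring closed is the five-membered lactone, formed by attack of the tethered carboxylate on the proximal allyl terminus C6 (5-exo with respect to the allyl unit) and not on C4, which would give a seven-membered ring at a fully substituted carbon. C7 is controlled by C8: in the conformer with C8–H eclipsing C6=C7 the bulky, non-coordinating OTES group shields one diene face, so C11 should enter anti to it; C6 is controlled by the E geometry of C6=C7 together with the overall syn addition of carbon and oxygen, which gives the trans-β,γ-disubstituted lactone (also the more stable one, so reversible ionisation of the allylic C6–O bond should not erode it). The step needs site selectivity for the diene over the three isolated olefins, secured by η4-binding and η3-allyl formation, which only the diene offers, and by capping the chain end as an internal propenyl and not a vinyl group; it needs regioselectivity, secured because C7 is the only diene terminus that is not fully substituted; and it needs the C4=C5 geometry to survive, which holds because exchange of the two C4 substituents would require a tertiary σ-alkylpalladium.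

Step 11
Reactants: 18 trans-α-methylene-γ-butyrolactone with C8–OTES
Product: 19 the C8 alcohol of 18
Conditions: PPTS (cat.), MeOH/CH2Cl2, 0 °C
Reagents that add atoms: none
Why: Acid-catalysed methanolysis removes the secondary TES ether selectively; the primary TBS ether, the PMB ether and the lactone are stable to PPTS at 0 °C.

Step 12
Reactants: 19 the C8 alcohol of 18; 20 (2R)-2-methylbutanoic acid
Product: 21 the C8 (2R)-2-methylbutanoate of 19
Conditions: DCC, DMAP (cat.), CH2Cl2, 0 °C to rt
Reagents that add atoms: none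
Why: Steglich esterification of the secondary alcohol; low temperature and catalytic DMAP keep the α-stereocentre of the acid intact.

Step 13
Reactants: 21 the C8 (2R)-2-methylbutanoate of 19
Product: 22 ten-membered carbocycle with C14–OPMB, C15–OTBS and the C8 ester (C1=C10 formed, C2 and C9 cis)
Conditions: second-generation Grubbs catalyst RuCl2(=CHPh)(H2IMes)(PCy3) (15 mol %, in portions), toluene (1 mM), 80 °C
Reagents that add atoms: none
Why: Ring-closing metathesis between the propenyl group (C1) and the 1,1-disubstituted allyl-ether olefin (C10) expels propene; the trans lactone and the C4=C5 olefin (C3 cis to C6) hold the two ends close, the ten-membered ring should accept the new trisubstituted olefin only with C2 and C9 cis (CH2OPMB trans to C2), and metathesis closures of ten-membered germacranolide-type rings carrying an α-methylene lactone are precedented, the acrylate-type methylene and the trisubstituted C4=C5 olefin being far less reactive toward the ruthenium carbene.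

Step 14
Reactants: 22 ten-membered carbocycle with C14–OPMB
Product: 23 the C14 allylic alcohol
Conditions: DDQ, CH2Cl2/pH 7 buffer (10:1), 0 °C
Reagents that add atoms: none
Why: Oxidative cleavage of the PMB ether by DDQ under neutral conditions leaves the silyl ether, both esters and the olefins untouched.

Step 15
Reactants: 23 the C14 allylic alcohol
Product: 24 the C14 aldehyde (C15–OTBS still in place)
Conditions: MnO2 (activated, excess), CH2Cl2, rt
Reagents that add atoms: none
Why: MnO2 oxidises only the allylic alcohol and gives the enal with the olefin geometry retained (CHO trans to C2, also the more stable enal geometry).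

Step 16
Reactants: 24 the C14 aldehyde with C15–OTBS
Product: 25 target, CNP0168859.5
Conditions: HF·pyridine, pyridine/THF, 0 °C to rt
Reagents that add atoms: none
Why: Buffered HF·pyridine cleaves the primary silyl ether under mildly acidic, non-nucleophilic conditions that should leave the enal, the α-methylene lactone and the ester intact.

**Compound list**

1 | 2-bromoprop-2-en-1-ol | OCC(Br)=C | starting material
2 | 1-{[(2-bromoprop-2-en-1-yl)oxy]methyl}-4-methoxybenzene | C=C(Br)COCc1ccc(OC)cc1 | intermediate
3 | methyl (2R)-oxirane-2-carboxylate (methyl (R)-glycidate) | COC(=O)[C@H]1CO1 | starting material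
4 | {3-[(4-methoxybenzyl)oxy]prop-1-en-2-yl}lithium (formed in situ) | [Li]C(=C)COCc1ccc(OC)cc1 | intermediate
5 | bromo{3-[(4-methoxybenzyl)oxy]prop-1-en-2-yl}magnesium (formed in situ) | Br[Mg]C(=C)COCc1ccc(OC)cc1 | intermediate
6 | methyl (2R)-2-hydroxy-4-{[(4-methoxybenzyl)oxy]methyl}pent-4-enoate | COC(=O)[C@H](O)CC(=C)COCc1ccc(OC)cc1 | intermediate
7 | methyl (2R)-4-{[(4-methoxybenzyl)oxy]methyl}-2-[(triethylsilyl)oxy]pent-4-enoate | COC(=O)[C@H](O[Si](CC)(CC)CC)CC(=C)COCc1ccc(OC)cc1 | intermediate
8 | (2R)-4-{[(4-methoxybenzyl)oxy]methyl}-2-[(triethylsilyl)oxy]pent-4-enal | O=C[C@H](O[Si](CC)(CC)CC)CC(=C)COCc1ccc(OC)cc1 | intermediate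
9 | (triphenylphosphoranylidene)acetaldehyde | O=CC=P(c1ccccc1)(c1ccccc1)c1ccccc1 | starting material
10 | (2E,4R)-6-{[(4-methoxybenzyl)oxy]methyl}-4-[(triethylsilyl)oxy]hepta-2,6-dienal | O=C/C=C/[C@H](O[Si](CC)(CC)CC)CC(=C)COCc1ccc(OC)cc1 | intermediate
11 | triethyl phosphonoacetate | CCOC(=O)CP(=O)(OCC)OCC | starting material
12 | (2E)-5-bromopent-2-ene | C/C=C/CCBr | starting material
13 | ethyl (5E)-2-(diethoxyphosphoryl)hept-5-enoate (racemic) | CCOC(=O)C(CC/C=C/C)P(=O)(OCC)OCC | intermediate
14 | ethyl (2E,4E,6R)-8-{[(4-methoxybenzyl)oxy]methyl}-2-[(3E)-pent-3-en-1-yl]-6-[(triethylsilyl)oxy]nona-2,4,8-trienoate | CCOC(=O)/C(CC/C=C/C)=C/C=C/[C@H](O[Si](CC)(CC)CC)CC(=C)COCc1ccc(OC)cc1 | intermediate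
15 | (2E,4E,6R)-8-{[(4-methoxybenzyl)oxy]methyl}-2-[(3E)-pent-3-en-1-yl]-6-[(triethylsilyl)oxy]nona-2,4,8-trien-1-ol | OC/C(CC/C=C/C)=C/C=C/[C@H](O[Si](CC)(CC)CC)CC(=C)COCc1ccc(OC)cc1 | intermediate
16 | tert-butyl({(2E,4E,6R)-8-{[(4-methoxybenzyl)oxy]methyl}-2-[(3E)-pent-3-en-1-yl]-6-[(triethylsilyl)oxy]nona-2,4,8-trien-1-yl}oxy)dimethylsilane | CC(C)(C)[Si](C)(C)OC/C(CC/C=C/C)=C/C=C/[C@H](O[Si](CC)(CC)CC)CC(=C)COCc1ccc(OC)cc1 | intermediate
17 | 2-bromoprop-2-enoic acid | C=C(Br)C(=O)O | starting material
18 | (4S,5R)-5-[(1E,5E)-2-({[tert-butyl(dimethyl)silyl]oxy}methyl)hepta-1,5-dien-1-yl]-4-[(1R)-3-{[(4-methoxybenzyl)oxy]methyl}-1-[(triethylsilyl)oxy]but-3-en-1-yl]-3-methylideneoxolan-2-one (trans lactone; C6, C7, C8 arranged as in the target) | C=C1C(=O)O[C@H](/C=C(/CO[Si](C)(C)C(C)(C)C)CC/C=C/C)[C@H]1[C@H](O[Si](CC)(CC)CC)CC(=C)COCc1ccc(OC)cc1 | intermediate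
19 | (4R,5R)-5-[(1E,5E)-2-({[tert-butyl(dimethyl)silyl]oxy}methyl)hepta-1,5-dien-1-yl]-4-[(1R)-1-hydroxy-3-{[(4-methoxybenzyl)oxy]methyl}but-3-en-1-yl]-3-methylideneoxolan-2-one | C=C1C(=O)O[C@H](/C=C(/CO[Si](C)(C)C(C)(C)C)CC/C=C/C)[C@H]1[C@H](O)CC(=C)COCc1ccc(OC)cc1 | intermediate
20 | (2R)-2-methylbutanoic acid | CC[C@@H](C)C(=O)O | starting material
21 | (1R)-1-{(2R,3R)-2-[(1E,5E)-2-({[tert-butyl(dimethyl)silyl]oxy}methyl)hepta-1,5-dien-1-yl]-4-methylidene-5-oxooxolan-3-yl}-3-{[(4-methoxybenzyl)oxy]methyl}but-3-en-1-yl (2R)-2-methylbutanoate | C=C1C(=O)O[C@H](/C=C(/CO[Si](C)(C)C(C)(C)C)CC/C=C/C)[C@H]1[C@H](OC(=O)[C@H](C)CC)CC(=C)COCc1ccc(OC)cc1 | intermediate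
22 | (3aR,4R,6E,10E,11aR)-10-({[tert-butyl(dimethyl)silyl]oxy}methyl)-6-{[(4-methoxybenzyl)oxy]methyl}-3-methylidene-2-oxo-2,3,3a,4,5,8,9,11a-octahydrocyclodeca[b]furan-4-yl (2R)-2-methylbutanoate | C=C1C(=O)O[C@@H]2/C=C(/CO[Si](C)(C)C(C)(C)C)CC/C=C(/COCc3ccc(OC)cc3)C[C@@H](OC(=O)[C@H](C)CC)[C@@H]12 | intermediate
23 | (3aR,4R,6E,10E,11aR)-10-({[tert-butyl(dimethyl)silyl]oxy}methyl)-6-(hydroxymethyl)-3-methylidene-2-oxo-2,3,3a,4,5,8,9,11a-octahydrocyclodeca[b]furan-4-yl (2R)-2-methylbutanoate | C=C1C(=O)O[C@@H]2/C=C(/CO[Si](C)(C)C(C)(C)C)CC/C=C(/CO)C[C@@H](OC(=O)[C@H](C)CC)[C@@H]12 | intermediate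
24 | (3aR,4R,6E,10E,11aR)-10-({[tert-butyl(dimethyl)silyl]oxy}methyl)-6-formyl-3-methylidene-2-oxo-2,3,3a,4,5,8,9,11a-octahydrocyclodeca[b]furan-4-yl (2R)-2-methylbutanoate | C=C1C(=O)O[C@@H]2/C=C(/CO[Si](C)(C)C(C)(C)C)CC/C=C(/C=O)C[C@@H](OC(=O)[C@H](C)CC)[C@@H]12 | intermediate
25 | (3aR,4R,6E,10E,11aR)-6-formyl-10-(hydroxymethyl)-3-methylidene-2-oxo-2,3,3a,4,5,8,9,11a-octahydrocyclodeca[b]furan-4-yl (2R)-2-methylbutanoate (CNP0168859.5) | C=C1C(=O)O[C@@H]2/C=C(/CO)CC/C=C(/C=O)C[C@@H](OC(=O)[C@H](C)CC)[C@@H]12 | target

**Step count and risks**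

Total steps: 16. Longest linear sequence: 15 steps (steps 1–5 and 7–16; step 6 is the side branch).

Steps most likely to fail, riskiest first:

Step 10. The carbopalladation may show poor facial selectivity with respect to C8. The η3-allyl may be diverted to β-hydride elimination (Heck-type trienes) before the C–O bond forms. An outer-sphere C–O closure may erode the trans ring fusion. The fallback replaces the palladium event by a radical–polar crossover annulation followed by a separate methylenation; it sets out from 16 and returns at 18. Treatment of 16 with excess malonic acid, Mn(OAc)3·2H2O and KOAc in AcOH at 40 °C should add the malonyl radical to C7 and oxidise the resulting allyl radical to the cation; the carboxyl group then closes at C6 under product-stability control to the trans α-carboxy lactone F1. Decarboxylative Mannich methylenation of the α-carboxy lactone F1 (aqueous formaldehyde, Et2NH, NaOAc/AcOH, 60 °C) then gives 18.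

Step 13. Oligomerisation may outrun closure of the strained ten-membered ring, and the ruthenium carbene may be drawn into the acrylate-type methylene of the lactone (eight-membered closure or catalyst sequestration). The fallback removes that olefin before the ring is closed; it sets out from 21 and returns at 22. Conjugate addition of Me2NH (THF/MeOH, 0 °C) to 21 gives the dimethylamine adduct F2. Ring-closing metathesis of the dimethylamine adduct F2 as its camphorsulfonate salt with the same ruthenium catalyst gives the cyclised amine adduct F3. Quaternisation of the cyclised amine adduct F3 with MeI and elimination with aqueous NaHCO3 restores the methylene group and gives 22.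

Step 5. The product enal may be homologated a second time by the ylide, and the α-silyloxy aldehyde may epimerise or eliminate at the temperature the weakly nucleophilic formyl ylide needs. The fallback builds the enal by ester olefination and redox adjustment; it sets out from 8 and returns at 10. Horner–Wadsworth–Emmons reaction of 8 with 11 (LiCl, i-Pr2NEt, MeCN, rt) gives the (E)-enoate F4. Reduction of the (E)-enoate F4 with i-Bu2AlH (CH2Cl2, −78 °C) gives the allylic alcohol F5. Oxidation of the allylic alcohol F5 with MnO2 (CH2Cl2, rt) gives 10.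

Further compounds

F1 | step 10 | 3-carboxy analogue of 18 saturated at C11: 5-[(1E,5E)-2-(TBS-oxymethyl)hepta-1,5-dienyl]-4-[(1R)-3-(PMB-oxymethyl)-1-(triethylsilyloxy)but-3-enyl]-2-oxooxolane-3-carboxylic acid (C11 epimers) | OC(=O)C1C(=O)O[C@H](/C=C(/CO[Si](C)(C)C(C)(C)C)CC/C=C/C)[C@H]1[C@H](O[Si](CC)(CC)CC)CC(=C)COCc1ccc(OC)cc1
F2 | step 13 | dimethylamine adduct of 21, 3-[(dimethylamino)methyl]oxolan-2-one (C11 epimers) | CN(C)CC1C(=O)O[C@H](/C=C(/CO[Si](C)(C)C(C)(C)C)CC/C=C/C)[C@H]1[C@H](OC(=O)[C@H](C)CC)CC(=C)COCc1ccc(OC)cc1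
F3 | step 13 | dimethylamine adduct of 22, 3-[(dimethylamino)methyl] ten-membered lactone (C11 epimers) | CN(C)CC1C(=O)O[C@@H]2/C=C(/CO[Si](C)(C)C(C)(C)C)CC/C=C(/COCc3ccc(OC)cc3)C[C@@H](OC(=O)[C@H](C)CC)[C@@H]12
F4 | step 5 | ethyl (2E,4R)-6-{[(4-methoxybenzyl)oxy]methyl}-4-[(triethylsilyl)oxy]hepta-2,6-dienoate | CCOC(=O)/C=C/[C@H](O[Si](CC)(CC)CC)CC(=C)COCc1ccc(OC)cc1
F5 | step 5 | (2E,4R)-6-{[(4-methoxybenzyl)oxy]methyl}-4-[(triethylsilyl)oxy]hepta-2,6-dien-1-ol | OC/C=C/[C@H](O[Si](CC)(CC)CC)CC(=C)COCc1ccc(OC)cc1
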